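Freeze the dissolved gas.

in all of them: gas phase 28 mM (held)
- autumn: substrate 0.10 M; run made earlier
- winter: substrate 0.15 M; run made earlier
- flask: substrate 0.20 M; time 12 h

- autumn (time / h: target / %): 1.50: 1.5; 4.00: 4.9; 8.00: 9.9; 12.0: 11.5
- winter (time / h: target / %): 3.00: 4.6; 6.00: 7.9; 10.0: 10.1; 12.0: 10.0

(standard deviation of a reading: 0.5 percentage points)

- percent here means substrate units held: one self-condensation product counts as two
- at the start none of the gas is dissolved
- what was read earlier has a scatter of 0.5 percentage points, one standard deviation
- what may be going on: gas phase <-> dissolved gas; substrate + dissolved gas -> target; dissolved gas + target -> over-reacted product; dissolved gas <-> dormant form; 2 substrate -> self-condensation product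

* the target standing at 12 h, as a percentage of the substrate charged
* the change that raises the amount of target at 12 h, in percent of the substrate charged most ("none" if none brings more than 2 percentage points) (Sunday's / Tuesday's / none)
* amount of target at 12 h, in percent of the substrate charged, after Sunday's

- Sunday's: doubling the saturation concentration of gas phase, all else as stated
- Tuesday's: doubling the transfer coefficient of the gas phase, all else as stated

Divide an early reading of each run by its time, 4.9% in 4.00 h for autumn and 4.6% in 3.00 h for winter, and average the two: 0.0138 h⁻¹. Call this the frozen-gas rate, the share of the charged substrate turned into target per hour while dissolved gas stands steady; it is an averaged early yield per charged substrate, read from scattered readings and not a pseudo-first-order constant, so carry it to another charge as a rough figure. Run as a straight line, it promises 16.6% at 12 h. Now find the border: winter's last reading is 0.604 of that line and autumn's is 0.695, so the bend deepens with charge. Of the listed steps, self-condensation is the one whose share per hour grows with charge, and it uses no gas.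

Continue the drop between the two runs, as my own reckoning, to 8.50% for the flask. Sunday's doubles the frozen-gas rate and leaves that bend, giving 17.0%. For Tuesday's, read the uptake lag from autumn's first two readings: about 0.397 h, a rough reading that costs 0.55 percentage points, less than the 2 points needed.

The forecast gives 8.8%, names none as the best change and puts Sunday's at 8.6%, holding that “more dissolved gas mainly reaches the peak sooner”; on Sunday's it stands below mine.

The flask gives 9.72%, the best change is Sunday's, and that change brings 16.3%. Sunday's adds 6.6 points and Tuesday's 0.22 points, with dissolved gas in the flask at 97.1% of saturation by 1.20 h. Divide the flask's 3.93% at 3.00 h by that time: 0.0131 h⁻¹, beside the frozen-gas rate of 0.0138 h⁻¹.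

    gas phase ⇌ dissolved gas, rate k1*(csat - [dissolved gas]) (kL = 5.10 h⁻¹)
    substrate + dissolved gas → target (k = 0.680 M⁻¹ h⁻¹)
    dissolved gas + target → over-reacted product (k = 0.560 M⁻¹ h⁻¹)
    dissolved gas ⇌ dormant form (K = 5.10, k = 0.0280 h⁻¹)
    2 substrate → self-condensation product (k = 0.450 M⁻¹ h⁻¹)

Take the neighbour charged with 0.050 M of substrate: the frozen-gas rate over 12 h gives 16.6%, and the computed neighbour stands at 14.7%, 0.886 of the line.

Readings and results stem from a simulated flask with made-up constants; scatter was added.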